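If G in the flask is charged differently, 50% conversion arrives at another moment, and the catalyst may stand at another stage of waking then, so I followed its clock as well as its charge.

| flask | Q | G | remark |
|---|---|---|---|
| alder | 0.10 M | 1.5 mM | run made earlier |
| elm | 0.17 M | 1.5 mM | run made earlier |
| cedar | 0.075 M | 3 mM | run made earlier |
| flask | 0.075 M | 1.5 mM |  |

| run | time / d | E / % | Q / % |
|---|---|---|---|
| alder | 1.04 | 38.1 | 63.1 |
| alder | 2.08 | 77.1 | 23.5 |
| alder | 3.00 | 92.4 | 8.1 |
| alder | 4.00 | 97.9 | 3.3 |
| alder | 5.00 | 99.6 | 0.6 |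
| alder | 6.00 | 100.1 | 0 |
| alder | 8.00 | 99.5 | 0 |
| elm | 0.625 | 16.4 | 82.5 |
| elm | 0.833 | 27.2 | 72.6 |
| elm | 1.25 | 47.8 | 53.1 |
| elm | 2.08 | 76.5 | 22.3 |
| elm | 3.00 | 92.4 | 8.4 |
| elm | 5.00 | 99.2 | 0.6 |
| elm | 8.00 | 99.9 | 0.3 |
| cedar | 1.25 | 72.6 | 27.8 |
| cedar | 3.00 | 99.1 | 0 |
| cedar | 4.00 | 100.5 | 0.5 |
| cedar | 6.00 | 99.9 | 0.9 |
| cedar | 8.00 | 98.7 | 0 |

(each reading ± 0.5 percentage points)

- factor on the rate of making E when 50% of the Q are converted if G is charged twice over
- factor on the rate when 50% of the Q are converted if G is charged at 0.15 mM instead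

I called D minus the logarithm of the fraction of Q left. At 3.00 d, alder and elm held Q 8.1% and 8.4%, so I took the flask, with the same G, to follow their percentages (pseudo-first-order in Q). Its neighbour cedar has the flask's Q and twice its G. At 1.25 d, cedar held Q 27.8%, and elm's 53.1% squared is 28.2%, so I took D at a given time to go with the charge. At 6.00 d, cedar read E 99.9%, which is 25.0 E per G charged; Q is the limiting reagent there, and I expected the flask to end likewise.

Elm's D rose at 0.750 /d, but alder's, from E between 3.00 d and 4.00 d, rose at K = 1.29 /d, which is faster. I wrote the balance of G with an unwoken share exp(−t/τ), so the working share is w = 1 − exp(−t/τ). Alder's late line then gave the waking time τ, the delay of that line (induction period), as 0.996 d. This is a rough reading, with scatter 0.5 percentage points on 2.10% of Q left.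

Elm's readings put 50% in the flask at 1.31 d, where w = 73.1%. With doubled G, that conversion needs the D of 70.7% of Q left, reached at 0.868 d, where w = 58.2%. With 0.15 mM, the late line gives 6.39 d and w = 99.8%. Charge ratio times w ratio gave me 1.59 and 0.137.

The forecast, reading "This lag depends on time, not on conversion or G", gave 1.64 and 0.128.

The flask gave 1.59 and 0.139, and it reached 50% conversion at 1.30 d.

    Q + X → X + E (k = 34.2 /M/h)
    G → X (k = 0.0403 /h)

At 85 percent conversion, at 2.48 d, my τ gives w = 91.7%, and the flask then held 90.9% of its catalyst as X.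

All runs are simulated for an exercise; noise was put on by code.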